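**Assumption:** the target has no stereocentre (it is achiral), so no stereocontrol is needed; 1,3-dimethoxy-5-propylbenzene and 2,6-dimethoxy-4-propylphenol (4-propylsyringol) are taken as catalogue chemicals.

## Retrosynthetic overview

1. Last step: hydrogenolysis of one benzyl ester and one benzyl ether (ring B CO2H and 4-OH).
2. Key disconnection: the depside C(=O)–O bond, giving ring A acid 4 and ring B phenol 10 (3-OH free, 2-OH hydrogen-bonded to the ester, 4-OH benzylated).
3. Ring A acid 4: Vilsmeier formylation then Pinnick oxidation of 1,3-dimethoxy-5-propylbenzene.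
4. Ring B phenol 10: 4-propylsyringol → O-demethylation → Kolbe–Schmitt carboxylation (only one kind of free ring position) → one-pot benzyl ester / 4-O-benzyl ether formation.
5. No ring is constructed: both benzene rings are bought, ring A is elaborated first, ring B second, then they are joined.

## Route

Step 1
Reactants: 1 1,3-dimethoxy-5-propylbenzene
Product: 3 2,4-dimethoxy-6-propylbenzaldehyde, via iminium chloride 2 (not isolated)
Conditions: POCl3 (1.2 equiv), DMF, 0 °C to 60 °C; then H2O, 50 °C
Reagents that add atoms: N,N-dimethylformamide, CN(C)C=O; water, O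
Why: Vilsmeier–Haack formylation, an electrophilic aromatic substitution that goes para to one OMe and ortho to the other (next to propyl) rather than at the more hindered position between the two OMe groups.

Step 2
Reactants: 3 2,4-dimethoxy-6-propylbenzaldehyde
Product: 4 2,4-dimethoxy-6-propylbenzoic acid
Conditions: NaClO2, NaH2PO4, 2-methyl-2-butene, t-BuOH/H2O, rt
Reagents that add atoms: sodium chlorite, [Na+].[O-]Cl=O
Why: Pinnick oxidation converts the hindered aryl aldehyde to the acid, with the alkene scavenging HOCl so the electron-rich ring is not chlorinated.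

Step 3
Reactants: 5 2,6-dimethoxy-4-propylphenol
Product: 6 5-propylbenzene-1,2,3-triol
Conditions: 48% aq HBr, AcOH, reflux, Ar
Reagents that add atoms: none
Why: Acidic aryl methyl ether cleavage (O-protonation, then SN2 attack of bromide on methyl) frees both outer hydroxyls; the pyrogallol is stable in acid under argon.

Step 4
Reactants: 6 5-propylbenzene-1,2,3-triol
Product: 8 2,3,4-trihydroxy-6-propylbenzoic acid, via potassium 2,3,4-trihydroxy-6-propylbenzoate 7 (not isolated)
Conditions: KHCO3 (5 equiv), CO2 (10 bar), degassed H2O, 110 °C; then 2 M HCl, 0 °C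
Reagents that add atoms: carbon dioxide, O=C=O
Why: Kolbe–Schmitt carboxylation of the electron-rich phenoxide ortho to OH; the two free ring positions are equivalent by symmetry, so only one regioisomer can form.

Step 5
Reactants: 8 2,3,4-trihydroxy-6-propylbenzoic acid
Product: 10 benzyl 4-(benzyloxy)-2,3-dihydroxy-6-propylbenzoate, via benzyl 2,3,4-trihydroxy-6-propylbenzoate 9 (not isolated)
Conditions: BnBr (2.1 equiv), KHCO3 (3 equiv), DMF, Ar, rt then 50 °C
Reagents that add atoms: benzyl bromide, BrCc1ccccc1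
Why: Chemoselective SN2 O-alkylation (Williamson type): the carboxylate reacts first, then bicarbonate ionises only the most acidic phenol (4-OH, para to the ester carbonyl); 2-OH is hydrogen-bonded to the ester and 3-OH is less acidic and flanked on both sides.

Step 6
Reactants: 4 2,4-dimethoxy-6-propylbenzoic acid; 10 benzyl 4-(benzyloxy)-2,3-dihydroxy-6-propylbenzoate
Product: 12 benzyl 4-(benzyloxy)-3-[(2,4-dimethoxy-6-propylbenzoyl)oxy]-2-hydroxy-6-propylbenzoate, via mixed trifluoroacetic anhydride 11 (not isolated)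
Conditions: TFAA (4 equiv), toluene, rt
Reagents that add atoms: none
Why: TFAA-mediated depside esterification: the hindered electron-rich acid is activated as its aroyl trifluoroacetate (acylium donor) and acylates the free 3-OH, while the 2-OH is deactivated by its hydrogen bond to the ester carbonyl.

Step 7
Reactants: 12 benzyl 4-(benzyloxy)-3-[(2,4-dimethoxy-6-propylbenzoyl)oxy]-2-hydroxy-6-propylbenzoate
Product: 13 2,4-dihydroxy-3-[(2,4-dimethoxy-6-propylbenzoyl)oxy]-6-propylbenzoic acid (target)
Conditions: H2 (1 atm), 10% Pd/C, EtOAc, rt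
Reagents that add atoms: none
Why: Catalytic hydrogenolysis removes the benzyl ester and the benzyl ether (two equivalents of toluene) under neutral conditions that leave the aryl ester and methyl ethers intact and avoid acyl migration.

## Compound list

1 | 1,3-dimethoxy-5-propylbenzene | CCCc1cc(OC)cc(OC)c1 | starting material
2 | [(2,4-dimethoxy-6-propylphenyl)methylidene]dimethylammonium chloride | CCCc1cc(OC)cc(OC)c1C=[N+](C)C.[Cl-] | intermediate (not isolated)
3 | 2,4-dimethoxy-6-propylbenzaldehyde | CCCc1cc(OC)cc(OC)c1C=O | intermediate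
4 | 2,4-dimethoxy-6-propylbenzoic acid | CCCc1cc(OC)cc(OC)c1C(=O)O | intermediate
5 | 2,6-dimethoxy-4-propylphenol (4-propylsyringol) | CCCc1cc(OC)c(O)c(OC)c1 | starting material
6 | 5-propylbenzene-1,2,3-triol | CCCc1cc(O)c(O)c(O)c1 | intermediate
7 | potassium 2,3,4-trihydroxy-6-propylbenzoate | CCCc1cc(O)c(O)c(O)c1C(=O)[O-].[K+] | intermediate (not isolated)
8 | 2,3,4-trihydroxy-6-propylbenzoic acid | CCCc1cc(O)c(O)c(O)c1C(=O)O | intermediate
9 | benzyl 2,3,4-trihydroxy-6-propylbenzoate | CCCc1cc(O)c(O)c(O)c1C(=O)OCc1ccccc1 | intermediate (not isolated)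
10 | benzyl 4-(benzyloxy)-2,3-dihydroxy-6-propylbenzoate | CCCc1cc(OCc2ccccc2)c(O)c(O)c1C(=O)OCc1ccccc1 | intermediate
11 | 2,4-dimethoxy-6-propylbenzoic trifluoroacetic anhydride | CCCc1cc(OC)cc(OC)c1C(=O)OC(=O)C(F)(F)F | intermediate (not isolated)
12 | benzyl 4-(benzyloxy)-3-[(2,4-dimethoxy-6-propylbenzoyl)oxy]-2-hydroxy-6-propylbenzoate | CCCc1cc(OC)cc(OC)c1C(=O)Oc1c(O)c(C(=O)OCc2ccccc2)c(CCC)cc1OCc1ccccc1 | intermediate
13 | 2,4-dihydroxy-3-[(2,4-dimethoxy-6-propylbenzoyl)oxy]-6-propylbenzoic acid | CCCc1cc(OC)cc(OC)c1C(=O)Oc1c(O)cc(CCC)c(C(=O)O)c1O | target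

## Summary

Total step count: 7 (ring A: steps 1–2; ring B: steps 3–5; union and deprotection: steps 6–7).
Longest linear sequence: 5 steps (5 → 6 → 8 → 10 → 12 → 13).

Three steps most likely to fail:

**Step 4 (Kolbe–Schmitt carboxylation).** The carboxylation is reversible, the position is flanked by propyl, and the pyrogallol is air-sensitive in base. The fallback sets out from 6 and carries the carboxyl as a formyl group until after the depside bond is made. Vilsmeier formylation of 6 (POCl3, DMF, MeCN; then H2O) gives 2,3,4-trihydroxy-6-propylbenzaldehyde F1. Selective 4-O-benzylation (BnBr 1.0 equiv, NaHCO3, DMF, 40 °C) gives 4-(benzyloxy)-2,3-dihydroxy-6-propylbenzaldehyde F2. Coupling with acid 4 (TFAA, toluene, rt) gives 6-(benzyloxy)-3-formyl-2-hydroxy-4-propylphenyl 2,4-dimethoxy-6-propylbenzoate F3. Pinnick oxidation (NaClO2, NaH2PO4, 2-methyl-2-butene, t-BuOH/H2O) gives 4-(benzyloxy)-3-[(2,4-dimethoxy-6-propylbenzoyl)oxy]-2-hydroxy-6-propylbenzoic acid F4. Hydrogenolysis (H2, 10% Pd/C, EtOAc) comes back to the route at 13.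

**Step 5 (one-pot ester and 4-O-benzyl ether formation).** Over-alkylation at 3-OH or oxidation of the triol are the risks. The fallback sets out from 8 and replaces acidity-controlled alkylation by sterically controlled silylation. The acid 8 is esterified only (BnBr 1.0 equiv, KHCO3, DMF, rt) and 9 is now isolated. TBSCl (1.05 equiv) and imidazole in DMF at 0 °C silylate the least hindered, non-chelated 4-OH to give benzyl 4-[(tert-butyldimethylsilyl)oxy]-2,3-dihydroxy-6-propylbenzoate F5. Coupling with 4 (TFAA, toluene, rt) gives benzyl 4-[(tert-butyldimethylsilyl)oxy]-3-[(2,4-dimethoxy-6-propylbenzoyl)oxy]-2-hydroxy-6-propylbenzoate F6. HF·pyridine in THF (non-basic, so no acyl migration) gives benzyl 3-[(2,4-dimethoxy-6-propylbenzoyl)oxy]-2,4-dihydroxy-6-propylbenzoate F7. Hydrogenolysis (H2, 10% Pd/C, EtOAc) comes back to the route at 13.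

**Step 6 (depside coupling).** A di-ortho-substituted acid must acylate a phenol flanked by OH and OBn, and C-acylation of ring B or reaction at 2-OH could compete. The fallback sets out from 4 and swaps the acid-mediated acylium transfer for a base-mediated acylation with an isolated acyl donor. Acid 4 with (COCl)2 and catalytic DMF in CH2Cl2 gives 2,4-dimethoxy-6-propylbenzoyl chloride F8, isolated by evaporation. F8 is added to 10 with Et3N and catalytic DMAP in CH2Cl2 at 0 °C, where the non-chelated 3-OH is acylated. This comes back to the route at 12.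

## Further compounds

F1 | step 4 | 2,3,4-trihydroxy-6-propylbenzaldehyde | CCCc1cc(O)c(O)c(O)c1C=O
F2 | step 4 | 4-(benzyloxy)-2,3-dihydroxy-6-propylbenzaldehyde | CCCc1cc(OCc2ccccc2)c(O)c(O)c1C=O
F3 | step 4 | 6-(benzyloxy)-3-formyl-2-hydroxy-4-propylphenyl 2,4-dimethoxy-6-propylbenzoate | CCCc1cc(OC)cc(OC)c1C(=O)Oc1c(O)c(C=O)c(CCC)cc1OCc1ccccc1
F4 | step 4 | 4-(benzyloxy)-3-[(2,4-dimethoxy-6-propylbenzoyl)oxy]-2-hydroxy-6-propylbenzoic acid | CCCc1cc(OC)cc(OC)c1C(=O)Oc1c(O)c(C(=O)O)c(CCC)cc1OCc1ccccc1
F5 | step 5 | benzyl 4-[(tert-butyldimethylsilyl)oxy]-2,3-dihydroxy-6-propylbenzoate | CCCc1cc(O[Si](C)(C)C(C)(C)C)c(O)c(O)c1C(=O)OCc1ccccc1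
F6 | step 5 | benzyl 4-[(tert-butyldimethylsilyl)oxy]-3-[(2,4-dimethoxy-6-propylbenzoyl)oxy]-2-hydroxy-6-propylbenzoate | CCCc1cc(OC)cc(OC)c1C(=O)Oc1c(O)c(C(=O)OCc2ccccc2)c(CCC)cc1O[Si](C)(C)C(C)(C)C
F7 | step 5 | benzyl 3-[(2,4-dimethoxy-6-propylbenzoyl)oxy]-2,4-dihydroxy-6-propylbenzoate | CCCc1cc(OC)cc(OC)c1C(=O)Oc1c(O)c(C(=O)OCc2ccccc2)c(CCC)cc1O
F8 | step 6 | 2,4-dimethoxy-6-propylbenzoyl chloride | CCCc1cc(OC)cc(OC)c1C(=O)Cl
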